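All runs were generated by integration from invented constants, and the scatter is random.

We met over a small charge of solid D stirred with X, to ask when to stop.

| flask | D | X | remark | time |
|---|---|---|---|---|
| birch | 0.083 M | 3 equiv | the very flask that is asked about, followed so far |  |
| ash | 0.056 M | 3 equiv | run made earlier |  |
| flask | 0.083 M | 3.00 equiv |  | 2.0 h |

| run | time / min | G / % |
|---|---|---|
| birch | 4.00 | 29 |
| birch | 6.00 | 41 |
| birch | 12.0 | 85 |
| birch | 25.0 | 91 |
| ash | 4.00 | 40 |
| ash | 8.00 | 78 |
| ash | 20.0 | 87 |
| ash | 50.0 | 75 |

(readings scatter by 2 percentage points)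

* the best time, 2.0 h at the latest, for G
* the amount of G, in percent of the D charged, at that time

- the earlier runs were read with a standard deviation of 2 percentage points
- at the start none of D is in solution
- a reading or a percentage of G counts all its forms, free or not

Minutes, kept by me. I reported that birch had reached a c_G pace of 5.67 mM min⁻¹ by 6.00 min and ash 5.46 mM min⁻¹ by 8.00 min. These are close although the charges differ, so I took one steady feed while solid D lasts, and at that pace the charge in this flask lasts 0.244 h.

I then proposed following one D to its fork, G kept or G lost. Ash, read at 20.0 min, later than the 9.87 min its charge lasts at that pace, shows 87%. I counted the missing part as lost over that time, a leak of 0.364 mM min⁻¹.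

My quantity is the leak share, leak pace over feed pace, 6.42%: the part of the D fed that is lost by the end of the feed. Both are paces in concentration, so in this reckoning the charge cancels. I committed to 93.6% at 0.244 h, as a rough reading, since each reading carries 2 percentage points.

The forecast, holding that “the rate is fixed in absolute concentration, not percent”, gave 93% at 0.27 h, later than my time.

The flask gives 93.1% at 0.231 h.

    D ⇌ Q, rate k1*(cs1 - [Q]) while solid is left; crystals form when [Q] > cs1 (solubility = 36.0 mM, k = 0.00300 s⁻¹)
    Q + X → G (k = 0.420 M⁻¹ s⁻¹)
    E ⇌ G, rate k3*(cs3 - [G]) while solid is left; crystals form when [G] > cs3 (solubility = 17.0 mM, k = 0.130 s⁻¹)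
    2 D → L (k = 4.80 × 10⁻⁵ M⁻¹ s⁻¹)
    G ⇌ Z (K = 1.40, k = 4.70 × 10⁻⁴ s⁻¹)

While D, the limiting reagent, stood in the flask, 9.14% at 0.200 h and 0% at 0.232 h with X still at 66.8%, it dissolved as Q, Q met X to give G, G came out as solid E, and Z grew to 6.55%, near the leak share 6.42%. After that, G passed on into Z, with G at 79.9% and Z at 19.9% by 1.00 h. In the neighbour charged with 0.021 M of D, the unchanged leak share gives 93.6%; the computed best there is 90.0%.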